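0.500 equiv of other conformer against one of substrate was the number I started from in this flask.

- violet: substrate 2.3 M; other conformer 0.50 equiv; the very flask that is asked about, followed so far
- flask: substrate 2.3 M; other conformer 0.500 equiv; time 80 min

violet run (percent of the substrate and other conformer together charged)

| time / min | target / % | isomer of the product / % |
|---|---|---|
| 8.00 | 13.1 | 16.5 |
| 15.0 | 3.6 | 20.2 |
| 25.0 | 1.3 | 20.3 |
| 30.0 | 0.3 | 22.1 |
| 40.0 | 1.1 | 22.6 |

(each reading ± 0.5 percentage points)

- share of target in target plus isomer of the product at 4.0 s
- share of target in target plus isomer of the product at 80 min

- percent here means substrate units held: one self-condensation product counts as two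
- steps under discussion: substrate <-> other conformer; substrate -> target; other conformer -> isomer of the product; other conformer <-> third conformer; third conformer -> third product; target -> over-reaction product; 2 other conformer -> self-condensation product; other conformer <-> dormant form

Both products start from nothing, so the early share of target is the rate into target over the two rates together. Since 4.0 s is far shorter than the first violet reading at 8.00 min, I took both conformers at their charged amounts. I also set the two rate constants equal, which was a guess. That leaves the charge share, [substrate]/([substrate]+[other conformer]) at the start, which here is 66.7%. I put the late share below 4.64%, the share read from the scattered violet readings at 40.0 min.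

The forecast, higher than my early share, said 80% at 4.0 s, “before any conformer exchange”, and 1% at 80 min. The flask gave 68.5% at 4.0 s and 0.425% at 80 min.

    substrate ⇌ other conformer (K = 0.960, k = 0.00370 s⁻¹)
    substrate → target (k = 0.00400 s⁻¹)
    other conformer → isomer of the product (k = 0.00370 s⁻¹)
    other conformer ⇌ third conformer (K = 1.30, k = 0.00220 s⁻¹)
    third conformer → third product (k = 0.00180 s⁻¹)
    target → over-reaction product (k = 0.00370 s⁻¹)
    2 other conformer → self-condensation product (k = 0.00350 L mol⁻¹ s⁻¹)
    other conformer ⇌ dormant form (K = 6.20, k = 0.00310 s⁻¹)

In this flask the half-life of target by its step to over-reaction product alone, 3.1 min, is short against 80 min. The share in this flask at 4.0 s stands 1.8 percentage points above the charge share. In odds that gap is a factor of 1.09, the selectivity factor of target over isomer of the product in this flask.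

In the neighbour flask with 0.850 equiv, the charge share is 54.1%, and with the factor it becomes 56.2%. The computed share of target in that neighbour flask at 4.0 s is 56.6%.

All runs stem from a simulated flask for an exercise; noise was put on by code.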